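## The problem

Marchantin C is a macrocyclic bis(bibenzyl). Four benzene rings form one 18-membered ring through two ethano bridges (ring A to ring B, ring C to ring D) and two diaryl ether bonds (ring B to ring C, ring D to ring A). The target has no stereocentre, so nothing in it can direct a reaction, and any stereocentre made on the way must be erasable. The difficulty lies in connectivity, in the placing of the two hydroxyls and in the closure of the large ring. The ring B–ring C ether sits on a ring B carbon flanked by the hydroxyl and the ethano bridge; a phenol this hindered is a poor nucleophile for a ring closure, so this bond is best made early and bimolecularly. The chain to be closed contains a para-phenylene and a meta-phenylene unit, and closure at an aromatic carbon normally needs an activating group that must later be removed, or forcing copper chemistry. Both free phenols are ortho-aryloxy phenols that oxidise easily, and the four benzylic methylenes do not tolerate radical or strongly oxidising reagents, so the hydroxyls should be released late. The enabling feature is the pattern of ring D: the hydroxyl carbon C1 is para to the bridge carbon C4 and ortho to the ether carbon C6. This is the pattern of a 4-substituted cyclohexanone functionalised at an α-carbon. Such a ketone has a mirror plane through C1 and C4, its two α-carbons are equivalent, and its carbonyl can first activate the α-carbon towards the ring A phenoxide and then become the C1 hydroxyl on dehydrogenation.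

## Retrosynthesis

**Target 17 to methyl ether 16.** Only the O–CH3 bond of ring B is cut. The methyl group arrives with the commercial ring B building block 5 and shields ring B through the oxidative step. The forward reaction is a BBr3 demethylation, which must leave both diaryl ethers intact.

**16 to the macrocyclic ketone 15.** Ring D is taken back to a cyclohexanone: a 2-aryloxy-4-alkylphenol is the doubly dehydrogenated form of a 2-aryloxy-4-alkylcyclohexanone. This turns the ether carbon C6 from an unactivated aromatic carbon into an sp3 carbon next to a carbonyl. The two stereocentres of 15 are of no consequence because both vanish on aromatisation. The forward reaction is a catalytic aerobic dehydrogenation that has to tolerate the α-aryloxy group and the benzylic methylenes.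

**15 to the bromoketone 13 (through phenoxide 14).** The O–C6 bond of ring D is cut, giving a ring A phenoxide and an α-bromocyclohexanone. This cut is preferred over its neighbours for three reasons:
- The ring B–ring C ether would need the hindered 2,6-disubstituted phenoxide as the ring-closing nucleophile.
- A closure at an ethano bridge (Wittig or McMurry type) is viable but leaves both ethers to be made at aromatic carbons and does not use the ring D pattern.
- In 13 the nucleophile is an unhindered para-alkyl phenoxide and the electrophile is a carbonyl-activated secondary bromide.

The precursor is acyclic and its phenol is stored as a silyl ether that fluoride opens in the flask. The forward step must favour ring closure and O-alkylation over oligomerisation, elimination and Favorskii contraction.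

**13 to 12 to 11.** The C–Br bond and both O–Si bonds are cut. Ketone 11 is symmetric, so its silyl enol ether 12 can only form one way (as a racemate), and the same silyl triflate protects the ring A phenol. Bromination through the enol ether, rather than of the ketone itself, keeps the halogen away from three electron-rich arenes.

**11 to 10 to 9.** These are functional group changes only. The ketone is masked as a dioxolane during assembly. Both ethano bridges are carried as alkenes and the ring A phenol as a benzyl ether, so one hydrogenation saturates both bridges and frees the phenol.

**9 to aldehyde 6 and phosphonium salt 8.** The ring A–ring B bridge is cut as a C=C bond (Wittig). Salt 8 comes in one step from commercial 4-(benzyloxy)benzyl chloride 7. Alkene geometry is irrelevant.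

**6 to phenol 4 and 2-fluoro-3-methoxybenzaldehyde 5.** The hindered ring B–ring C ether is cut in the sense of a nucleophilic aromatic substitution. Ring B is the electrophile, activated by its own ortho formyl group, which is also the handle for the next Wittig reaction. Copper-mediated arylation of 2-hydroxy-3-methoxybenzaldehyde was weighed, but that phenol is di-ortho-substituted and chelating, so ring B is better used as the electrophile.

**4 to phosphonium salt 2 and aldehyde 3.** The ring C–ring D bridge is cut as a C=C bond. The commercial ketal aldehyde 3 brings ring D as a protected 4-substituted cyclohexanone. Salt 2 comes in one step from 3-hydroxybenzyl alcohol 1.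

## Roads not taken

**Alternative 1:** Ring A is cut at two of its C–C bonds, giving a 2-aryloxybuta-1,3-diene on the ring D oxygen and a terminal ynone on the ring B side chain (seco compound A2). A macrocyclising Diels–Alder reaction would then build ring A and the macrocycle together, giving the 1-aryloxy-4-acylcyclohexa-1,4-diene A1.
- Merits: two C–C bonds, one carbocycle and the macrocycle form in one step. The donor at diene C2 and the acceptor on the alkyne predict the needed 1,4 ("para") pattern. A1 needs to lose only two hydrogens to become aromatic, which is easier than the double dehydrogenation of ketone 15; here the alternative is better.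
- Weak points: A2 carries two fragile groups. The 2-aryloxydiene is an enol ether that hydrolyses and polymerises and is awkward to install on a guaiacol-type phenol. The ynone has an acidic methylene between arene and carbonyl and can isomerise or take up nucleophiles. The cycloaddition has a long tether, so it needs heat and dilution, conditions under which the diene degrades, and the tether may override the electronic regiochemistry. The bridge ketone is not in the target and must be removed, and ring D needs its own methyl ether, so three or four operations follow the key step against two in the chosen plan.
- Comparison: the chosen plan sets stable, storable precursors (a bromoketone and a silyl ether) and an activating carbonyl that ends up as the target's own hydroxyl against the greater bond-forming power of A2 to A1.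

**Alternative 2:** The hindered ring B–ring C ether is cut, with ring C activated as an η6-chloroarene cyclopentadienylruthenium cation (seco complex A4). The ring B phenoxide would displace chloride at room temperature to give complex A3. Photolysis in acetonitrile would release marchantin C dimethyl ether A5, and BBr3 would finish.
- Merits: the cationic metal makes an otherwise inert chloroarene reactive under mild base. This type of cycloetherification has direct precedent for macrocyclic diaryl ethers, which is stronger precedent than the chosen ring closure has. No redox adjustment is needed, and two steps follow the key step, the same as in the chosen plan.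
- Weak points: a full equivalent of ruthenium is consumed. The metal must sit on ring C alone. Late complexation with [CpRu(NCMe)3]PF6 would prefer the oxygenated rings. Early complexation means carrying a cationic sandwich salt, with acidified benzylic positions, through ylide chemistry and hydrogenation. The ring-closing nucleophile is the 2,6-disubstituted phenoxide, the worst of the four oxygens.
- Comparison: the chosen plan concedes the better precedent. It sets against it neutral, chromatographable intermediates, a metal used only catalytically in one step, and the hindered ether made by a simple bimolecular substitution instead of in the ring closure.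

**Alternative 3:** The same ring D–ring A ether is cut, but with reversed polarity. A ring D phenoxide would attack a ring A fluoroarene activated by a para ketone on the bridge carbon (seco compound A7), giving the macrocyclic deoxybenzoin A6. The ketone would then be reduced away and two methyl ethers cleaved.
- Merits: substitution of a para-acyl aryl fluoride is textbook chemistry, and this kind of closure is proven for macrocyclic diaryl ethers. All rings stay aromatic. The ketone sits on a carbon that is CH2 in the target, so its removal is routine. In precedent for the closure this road is ahead of the chosen plan.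
- Weak points: a ketone is only a moderate activator, so the closure needs heat. The deoxybenzoin methylene of A7 is about as acidic as the phenol, and its enolate cancels the activation and opens aldol and arylation side paths. Ring D needs a methyl ether, and the ketone is an auxiliary that costs at least one step to erase.
- Comparison: the chosen plan also has an enolisable ketone beside its electrophile, so it is not free of base-induced side reactions. It offers a far better leaving group at an sp3 carbon (closure near 50 °C), an activating group that is kept as the ring D hydroxyl, and the same two steps after closure without a deoxygenation.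

Key step: step 10

Remark on the chemistry: the Wittig products 4, 6 and 9 are carried on as E/Z mixtures (SMILES without alkene geometry), since every C=C bond is hydrogenated in step 6. Compounds 12 to 15 are racemic, with one enantiomer drawn. Compounds 1, 3, 5 and 7 are taken as commercial.

## Route

Step 1
Reactants: 1 3-hydroxybenzyl alcohol
Product: 2 (3-hydroxybenzyl)triphenylphosphonium bromide
Conditions: PPh3·HBr, MeCN, reflux
Reagents that add atoms: triphenylphosphine hydrobromide, [Br-].c1ccc(cc1)[PH+](c1ccccc1)c1ccccc1
Why: Direct conversion of a benzylic alcohol into its phosphonium salt: protonation and loss of water, then capture of the benzylic electrophile by the phosphine; the phenol is inert under these acidic conditions.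

Step 2
Reactants: 2 (3-hydroxybenzyl)triphenylphosphonium bromide; 3 1,4-dioxaspiro[4.5]decane-8-carbaldehyde
Product: 4 3-[2-(1,4-dioxaspiro[4.5]decan-8-yl)ethenyl]phenol (E/Z mixture)
Conditions: KOtBu (2.05 equiv), THF, 0 °C; then 3, 0 °C to rt; aq. NH4Cl work-up
Reagents that add atoms: none
Why: Wittig olefination; two equivalents of base give the phenoxide ylide, a semi-stabilised benzylide that is preformed so that no free base meets the enolisable aldehyde. The alkene geometry does not matter because the bond is hydrogenated in step 6.

Step 3
Reactants: 4 3-[2-(1,4-dioxaspiro[4.5]decan-8-yl)ethenyl]phenol; 5 2-fluoro-3-methoxybenzaldehyde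
Product: 6 2-{3-[2-(1,4-dioxaspiro[4.5]decan-8-yl)ethenyl]phenoxy}-3-methoxybenzaldehyde (E/Z mixture)
Conditions: K2CO3, DMF, 110 °C
Reagents that add atoms: none
Why: Nucleophilic aromatic substitution by addition–elimination: the ortho formyl group stabilises the Meisenheimer adduct and fluoride is the best leaving group for this mechanism. The ketal and the alkene are inert to carbonate, and the hindered ring B–ring C ether is made before any macrocyclic constraint exists.

Step 4
Reactants: 7 4-(benzyloxy)benzyl chloride
Product: 8 [4-(benzyloxy)benzyl]triphenylphosphonium chloride
Conditions: PPh3, toluene, reflux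
Reagents that add atoms: triphenylphosphine, c1ccc(cc1)P(c1ccccc1)c1ccccc1
Why: SN2 quaternisation of the phosphine by a reactive benzylic chloride; the salt should precipitate from toluene.

Step 5
Reactants: 6 2-{3-[2-(1,4-dioxaspiro[4.5]decan-8-yl)ethenyl]phenoxy}-3-methoxybenzaldehyde; 8 [4-(benzyloxy)benzyl]triphenylphosphonium chloride
Product: 9 8-{2-[3-(2-{2-[4-(benzyloxy)phenyl]ethenyl}-6-methoxyphenoxy)phenyl]ethenyl}-1,4-dioxaspiro[4.5]decane (E/Z mixture at both alkenes)
Conditions: K2CO3, 18-crown-6 (cat.), CH2Cl2, reflux
Reagents that add atoms: none
Why: Wittig olefination under solid–liquid phase-transfer conditions, the standard way to stilbene precursors of bibenzyls; the mild base leaves the ketal and the diaryl ether untouched.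

Step 6
Reactants: 9 bis-alkene benzyl ether from step 5
Product: 10 4-{2-[2-(3-[2-(1,4-dioxaspiro[4.5]decan-8-yl)ethyl]phenoxy)-3-methoxyphenyl]ethyl}phenol
Conditions: H2 (1 atm), 10% Pd/C, EtOAc–EtOH, rt
Reagents that add atoms: none
Why: Heterogeneous catalytic hydrogenation should saturate both disubstituted alkenes and hydrogenolyse the benzyl ether in one operation; the ketal survives because no acid is present, and the diaryl and methyl ethers are inert.

Step 7
Reactants: 10 phenol ketal from step 6
Product: 11 4-[2-(3-{2-[2-(4-hydroxyphenyl)ethyl]-6-methoxyphenoxy}phenyl)ethyl]cyclohexan-1-one
Conditions: 1 M aq. HCl, THF, rt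
Reagents that add atoms: water, O
Why: Acid-catalysed hydrolysis of the dioxolane; no other group in 10 is acid-labile at room temperature.

Step 8
Reactants: 11 phenol ketone from step 7
Product: 12 bis-silyl compound: tert-butyldimethylsilyl ether of the ring A phenol and tert-butyldimethylsilyl enol ether of the ketone (4-substituted 1-silyloxycyclohex-1-ene, racemic)
Conditions: TBSOTf (2.4 equiv), Et3N (3 equiv), CH2Cl2, 0 °C to rt
Reagents that add atoms: tert-butyldimethylsilyl trifluoromethanesulfonate, CC(C)(C)[Si](C)(C)OS(=O)(=O)C(F)(F)F
Why: Soft enolisation with a silyl triflate and an amine converts the ketone into its silyl enol ether and silylates the phenol at the same time. The two α-carbons of the 4-substituted cyclohexanone are enantiotopic, so one constitution forms, as a racemate.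

Step 9
Reactants: 12 bis-silyl compound from step 8
Product: 13 trans-2-bromo-4-[2-(3-{2-[2-(4-{[tert-butyl(dimethyl)silyl]oxy}phenyl)ethyl]-6-methoxyphenoxy}phenyl)ethyl]cyclohexan-1-one (racemic)
Conditions: NBS (1.0 equiv), NaHCO3, THF, −78 °C to 0 °C
Reagents that add atoms: N-bromosuccinimide, O=C1CCC(=O)N1Br
Why: Electrophilic bromination of a silyl enol ether, which at low temperature is far more nucleophilic than the aryl rings. Axial attack on the half-chair with the side chain equatorial should place bromine trans to the C4 substituent; any cis isomer is carried along, since both stereocentres are erased in step 11.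

Step 10
Reactants: 13 trans-2-bromoketone aryl silyl ether from step 9
Product: 15 macrocyclic cis-2-aryloxy-4-alkylcyclohexanone (ring D as cyclohexanone; ring B methyl ether; racemic), via caesium phenoxide 14 (not isolated)
Conditions: CsF (3 equiv), DMF, 50 °C; 13 added by syringe pump over 12 h to a final 2 mM
Reagents that add atoms: none
Why: Fluoride attacks silicon of the aryl silyl ether and releases the caesium phenoxide 14 gradually and without an added Brønsted base, so its stationary concentration stays low. The phenoxide oxygen then displaces bromide from the α-carbon of the cyclohexanone by SN2, a displacement accelerated by the adjacent carbonyl π* orbital and best aligned when the C–Br bond is axial, as in the trans isomer 13. The closest known reaction type is the Williamson-type O-alkylation of phenoxides with 2-halocyclohexanones to give 2-aryloxycyclohexanones, run here intramolecularly. The 18-membered ring closes by an 18-exo-tet attack at an sp3 carbon while ring D is still a mobile chair, which avoids much of the strain of an attack on a flat arene. The new C–O stereocentre arises by inversion at the bromide carbon, so its configuration relative to C4 (cis, both substituents equatorial) follows from that of 13; it needs no further control, because both stereocentres disappear in step 11 and a cis/trans mixture serves equally. Ring closure has to beat oligomerisation, which high dilution, slow addition and the slow release of phenoxide are meant to secure. O-alkylation has to beat C-alkylation, elimination and Favorskii contraction, which the loosely paired caesium phenoxide in DMF, the weak basicity of fluoride and phenoxide and the absence of alkoxide favour. No regiochemical question arises, because 13 has a single C–Br bond, placed by the symmetry of ketone 11.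

Step 11
Reactants: 15 macrocyclic cis-2-aryloxy-4-alkylcyclohexanone
Product: 16 marchantin C mono-methyl ether (methyl ether of the ring B hydroxyl; ring D hydroxyl free)
Conditions: Pd(O2CCF3)2 (5 mol %), 2-(dimethylamino)pyridine (10 mol %), TsOH (20 mol %), O2 (1 atm), DMSO, 80 °C
Reagents that add atoms: none
Why: Palladium-catalysed aerobic dehydrogenation of a cyclohexanone to a phenol: divalent palladium forms the α-palladated ketone, β-hydride elimination gives the enone, a second cycle gives the dienone, which tautomerises, and O2 reoxidises zerovalent palladium. The carbonyl oxygen becomes the C1 hydroxyl, ortho to the ether and para to the bridge, and both stereocentres are erased.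

Step 12
Reactants: 16 marchantin C mono-methyl ether
Product: 17 marchantin C
Conditions: BBr3 (4 equiv), CH2Cl2, −78 °C to rt; then H2O
Reagents that add atoms: none
Why: Lewis acid cleavage of an aryl methyl ether: boron coordinates the methoxy oxygen and bromide removes the methyl group by SN2. Diaryl ethers are not cleaved, and aqueous work-up hydrolyses the aryloxyboron species.

## Compound list

1 | 3-hydroxybenzyl alcohol | OCc1cccc(O)c1 | starting material
2 | (3-hydroxybenzyl)triphenylphosphonium bromide | [Br-].Oc1cccc(C[P+](c2ccccc2)(c2ccccc2)c2ccccc2)c1 | intermediate
3 | 1,4-dioxaspiro[4.5]decane-8-carbaldehyde | O=CC1CCC2(CC1)OCCO2 | starting material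
4 | 3-[2-(1,4-dioxaspiro[4.5]decan-8-yl)ethenyl]phenol (E/Z mixture) | Oc1cccc(C=CC2CCC3(CC2)OCCO3)c1 | intermediate
5 | 2-fluoro-3-methoxybenzaldehyde | COc1cccc(C=O)c1F | starting material
6 | 2-{3-[2-(1,4-dioxaspiro[4.5]decan-8-yl)ethenyl]phenoxy}-3-methoxybenzaldehyde (E/Z mixture) | COc1cccc(C=O)c1Oc1cccc(C=CC2CCC3(CC2)OCCO3)c1 | intermediate
7 | 4-(benzyloxy)benzyl chloride | ClCc1ccc(OCc2ccccc2)cc1 | starting material
8 | [4-(benzyloxy)benzyl]triphenylphosphonium chloride | [Cl-].c1ccc(cc1)COc1ccc(C[P+](c2ccccc2)(c2ccccc2)c2ccccc2)cc1 | intermediate
9 | 8-{2-[3-(2-{2-[4-(benzyloxy)phenyl]ethenyl}-6-methoxyphenoxy)phenyl]ethenyl}-1,4-dioxaspiro[4.5]decane (E/Z mixture at both alkenes) | COc1cccc(C=Cc2ccc(OCc3ccccc3)cc2)c1Oc1cccc(C=CC2CCC3(CC2)OCCO3)c1 | intermediate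
10 | 4-{2-[2-(3-[2-(1,4-dioxaspiro[4.5]decan-8-yl)ethyl]phenoxy)-3-methoxyphenyl]ethyl}phenol | COc1cccc(CCc2ccc(O)cc2)c1Oc1cccc(CCC2CCC3(CC2)OCCO3)c1 | intermediate
11 | 4-[2-(3-{2-[2-(4-hydroxyphenyl)ethyl]-6-methoxyphenoxy}phenyl)ethyl]cyclohexan-1-one | COc1cccc(CCc2ccc(O)cc2)c1Oc1cccc(CCC2CCC(=O)CC2)c1 | intermediate
12 | bis-silyl compound: ring A aryl tert-butyldimethylsilyl ether and ring D tert-butyldimethylsilyl enol ether (racemic, one enantiomer drawn) | CC(C)(C)[Si](C)(C)OC1=CC[C@H](CCc2cccc(c2)Oc2c(OC)cccc2CCc2ccc(O[Si](C)(C)C(C)(C)C)cc2)CC1 | intermediate
13 | trans-2-bromo-4-substituted cyclohexanone aryl silyl ether (racemic, one enantiomer drawn) | O=C1CC[C@@H](CCc2cccc(c2)Oc2c(OC)cccc2CCc2ccc(O[Si](C)(C)C(C)(C)C)cc2)C[C@@H]1Br | intermediate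
14 | caesium phenoxide of the trans-2-bromoketone (racemic; formed in the flask) | O=C1CC[C@@H](CCc2cccc(c2)Oc2c(OC)cccc2CCc2ccc([O-])cc2)C[C@@H]1Br.[Cs+] | intermediate
15 | macrocyclic cis-2-aryloxy-4-alkylcyclohexanone, ring B methyl ether (racemic, one enantiomer drawn) | O=C1CC[C@@H]2C[C@H]1Oc1ccc(cc1)CCc1cccc(OC)c1Oc1cccc(c1)CC2 | intermediate
16 | marchantin C mono-methyl ether (ring B methoxy, ring D hydroxyl free) | Oc1ccc2cc1Oc1ccc(cc1)CCc1cccc(OC)c1Oc1cccc(c1)CC2 | intermediate
17 | marchantin C | Oc1ccc2cc1Oc1ccc(cc1)CCc1cccc(O)c1Oc1cccc(c1)CC2 | target

## Step count and risks

Total step count: 12. Longest linear sequence: 11 steps (steps 1 to 3 and 5 to 12, from 1); step 4 is a one-step side branch.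

**Step 10 (key step).** The closure of the 18-membered ring may be slow. In that case intermolecular etherification to oligomers, loss of HBr to the cyclohexenone in the basic fluoride/phenoxide medium, or exchange of bromide for fluoride would take over. The electrophile is a secondary bromide and the chain must fold around two aryl ether hinges. The fallback sets out from 12 and returns at 15. Rubottom oxidation of the silyl enol ether (mCPBA, NaHCO3, CH2Cl2, 0 °C) should give the 2-silyloxy ketone F1. Buffered HF·pyridine in THF would remove both silyl groups and give the α-hydroxy ketone phenol F2; the buffer is there to avoid α-ketol transposition. A Mitsunobu macrocyclisation (PPh3, DIAD, toluene, high dilution) would then form the same C6–O bond with inversion under non-basic conditions and deliver 15.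

**Step 11.** The dehydrogenation may stall after the first desaturation, or the catalyst may fall out as palladium metal, because the α-carbon bearing the aryloxy group is slow to palladate. The electron-rich product may also be oxidised further under O2. The fallback sets out from 15 and returns at 16, and does the two desaturations one at a time with stoichiometric reagents:
- Kinetic enolisation on the methylene side (LDA, TMSCl, THF, −78 °C) gives the silyl enol ether F3.
- Saegusa–Ito oxidation (Pd(OAc)2, MeCN, rt) gives the macrocyclic 6-aryloxycyclohex-2-enone F4.
- A second kinetic enolisation (LDA, TMSCl) gives the cross-conjugated 2-silyloxydiene F5.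
- A second Pd(OAc)2 oxidation gives the dienone, which tautomerises to 16.

**Step 9.** Bromination of the electron-rich rings A and B, or a second bromination at the other α-carbon, may compete if the enol ether is partly hydrolysed before it meets the reagent. The fallback sets out from 11 and returns at 13. Selective silylation of the phenol (TBSCl, imidazole, DMF) gives the aryl silyl ether ketone F6. This is brominated at the α-carbon with phenyltrimethylammonium tribromide in THF at 0 °C, a reagent that brominates ketones through their enols in preference to activated arenes.

**Step 3.** Substitution may be slow at a fluoride flanked by two ortho substituents with only one activating group. At the temperature then needed, the aldehyde may be consumed by disproportionation or by dimethylamine from the breakdown of DMF. The fallback sets out from 4 and returns at 6. It is a copper-catalysed Ullmann etherification of 4 with commercial 2-bromo-3-methoxybenzaldehyde (CuI, N,N-dimethylglycine, Cs2CO3, dioxane, 90 °C), in which the ortho formyl group assists the monovalent copper catalyst. It gives 6 directly and makes no new compound (F0).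

## Further compounds

F1 | step 10 | 2-[tert-butyl(dimethyl)silyloxy]-4-substituted cyclohexanone, ring A aryl silyl ether (racemic, mixture of diastereomers) | O=C1CCC(CCc2cccc(c2)Oc2c(OC)cccc2CCc2ccc(O[Si](C)(C)C(C)(C)C)cc2)CC1O[Si](C)(C)C(C)(C)C
F2 | step 10 | 2-hydroxy-4-[2-(3-{2-[2-(4-hydroxyphenyl)ethyl]-6-methoxyphenoxy}phenyl)ethyl]cyclohexan-1-one (racemic, mixture of diastereomers) | O=C1CCC(CCc2cccc(c2)Oc2c(OC)cccc2CCc2ccc(O)cc2)CC1O
F3 | step 11 | trimethylsilyl enol ether of 15 on the methylene side (racemic, one enantiomer drawn) | C[Si](C)(C)OC1=CC[C@@H]2C[C@H]1Oc1ccc(cc1)CCc1cccc(OC)c1Oc1cccc(c1)CC2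
F4 | step 11 | macrocyclic 6-aryloxy-4-alkylcyclohex-2-enone (racemic, one enantiomer drawn) | O=C1C=C[C@@H]2C[C@H]1Oc1ccc(cc1)CCc1cccc(OC)c1Oc1cccc(c1)CC2
F5 | step 11 | macrocyclic 1-aryloxy-2-(trimethylsilyloxy)cyclohexa-1,3-diene (racemic, one enantiomer drawn) | C[Si](C)(C)OC1=C2C[C@@H](C=C1)CCc1cccc(c1)Oc1c(OC)cccc1CCc1ccc(O2)cc1
F6 | step 9 | 4-[2-(3-{2-[2-(4-{[tert-butyl(dimethyl)silyl]oxy}phenyl)ethyl]-6-methoxyphenoxy}phenyl)ethyl]cyclohexan-1-one | O=C1CCC(CCc2cccc(c2)Oc2c(OC)cccc2CCc2ccc(O[Si](C)(C)C(C)(C)C)cc2)CC1
F0 | step 3 | none | none
A1 | alternative 1 | macrocyclic 1-aryloxy-4-acylcyclohexa-1,4-diene | COc1ccc2cc1OC1=CCC(=CC1)C(=O)Cc1cccc(OC)c1Oc1cccc(c1)CC2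
A2 | alternative 1 | seco 2-aryloxybuta-1,3-diene with terminal ynone | COc1ccc(CCc2cccc(Oc3c(OC)cccc3CC(=O)C#C)c2)cc1OC(=C)C=C
A3 | alternative 2 | marchantin C dimethyl ether bound η6 through ring C to cyclopentadienylruthenium hexafluorophosphate | COc1ccc2cc1Oc1ccc(cc1)CCc1cccc(OC)c1Oc1cccc(c1)CC2.[Ru+2].[cH-]1cccc1.F[P-](F)(F)(F)(F)F
A4 | alternative 2 | seco ring B phenol with ring C chloroarene bound η6 to cyclopentadienylruthenium hexafluorophosphate | COc1ccc(CCc2cccc(Cl)c2)cc1Oc1ccc(CCc2cccc(OC)c2O)cc1.[Ru+2].[cH-]1cccc1.F[P-](F)(F)(F)(F)F
A5 | alternative 2 | marchantin C dimethyl ether | COc1ccc2cc1Oc1ccc(cc1)CCc1cccc(OC)c1Oc1cccc(c1)CC2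
A6 | alternative 3 | macrocyclic deoxybenzoin (ketone on the ring A side of the A–B bridge) | COc1ccc2cc1Oc1ccc(cc1)C(=O)Cc1cccc(OC)c1Oc1cccc(c1)CC2
A7 | alternative 3 | seco ring D phenol with 4-fluorophenyl ketone | COc1ccc(CCc2cccc(Oc3c(OC)cccc3CC(=O)c3ccc(F)cc3)c2)cc1O
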